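The earlier runs and the new flask were generated by integration for an exercise, and the scatter is random.

At early times the south flask, the one asked about, looked clean. At 5.00 h the part of the charged E that was neither E nor Q was 2.30%, but by 72.0 h it was 26.2%. The missing part grew after Q had grown, so I took it to follow Q. I had to choose what to do to this flask at 5.0 d.

| flask | E | D | X | L | remark | time |
|---|---|---|---|---|---|---|
| south | 0.10 M | 1.2 equiv | 5 equiv | 1 mol% | the very flask that is asked about, followed so far |  |
| south-west | 0.067 M | 1.2 equiv | 5 equiv | 1 mol% | run made earlier |  |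
| flask | 0.10 M | 1.20 equiv | 5.00 equiv | 1 mol% |  | 5.0 d |

| run | time / h | Q / % | E / % |
|---|---|---|---|
| south | 5.00 | 9.8 | 87.9 |
| south | 15.0 | 26.9 | 69.1 |
| south | 25.0 | 33.3 | 57.6 |
| south | 40.0 | 38.3 | 47.1 |
| south | 60.0 | 41.2 | 34.7 |
| south | 72.0 | 42.6 | 31.2 |
| south-west | 3.00 | 3.7 | 95.5 |
| south-west | 6.00 | 7.2 | 94.0 |
| south-west | 8.00 | 6.7 | 89.0 |
| south-west | 12.0 | 12.7 | 85.2 |
| south-west | 15.0 | 12.7 | 85.2 |
| south-west | 20.0 | 17.2 | 80.0 |

(scatter of a reading: 1 percentage point)

- Q, in percent of the E first charged, at 5.0 d
- the remedy with the largest gain of Q, or "none" below 2 percentage points (noon / dawn / winter / midnight / none)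
- Q present, with what was taken out counted in, in percent of the E first charged, after winter
- Q present, with what was taken out counted in, in percent of the E first charged, after midnight

- noon: at 5.0 d add L, 50.0% of the amount charged, then wait 10 d
- dawn: change nothing and wait 10 d more
- winter: at 5.0 d take out 90% of the Q then present, then wait 10 d
- midnight: at 5.0 d add D, 50.0% of the amount charged, then wait 10 d

- Q that was removed still counts
- additions bring no volume worth counting

I carried one number, the shadow ratio: missing E per point of Q, that is (charged E − cE − cQ)/cQ. As read in the south flask it went from 0.273 at 25.0 h to 0.615 at 72.0 h. In logarithms that is a slope of 0.767 against time, and the same straight line gives a shadow ratio at 5.0 d of 0.910. A like line through the E readings at 40.0 h and 72.0 h gave E 21.8%, so I reckoned Q as (charged E − cE)/(1 + ratio), which is 40.9%. Of the E gone by then, 52.4% would stand as Q, so I would take Q out and not wait. If the missing part never returned, Q and E together, 62.7%, would be the ceiling for winter.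

The forecast gave 45.5% now, winter as best, 55% after winter and 51% after midnight, holding that the runs “favours inhibition by Q, not ageing”. My Q now was lower than its figure, and my ceiling stood higher than its winter.

    Q ⇌ G (K = 1.00, k = 3.20 × 10⁻⁴ min⁻¹)
    E + D + L → L + Q (k = 3.80 M⁻² min⁻¹)
    X + D + L → L + J (k = 0.0240 M⁻² min⁻¹)

The south flask held Q 43.5% at 5.0 d. winter gained most, 24 percentage points, reaching 67.1%, which is 3.7 points above that flask's Q and E together, so some Q came from G; midnight gave 49.9%. In that flask the step to Q had done half its turnover up to 5.0 d by 23.4 h, and the step from Q to G later, by 46.6 h; at 120 h G stood to Q as 0.842, with E 19.9% and D 29.0% left. With my ratio 0.910, the neighbour flask at 0.25 M of E, ending with E 1.87%, reckons to Q 51.4%, and it held 50.3%.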